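With the ring numbered C1 (single prenyl), C2 (O), C3 (gem-diprenyl), C4 (O), C5 (benzoyl), C6 (O), the benzoyl carbon, C5 and C6–O are carried as a 3-phenylisoxazole whose 4-ester carbon is C4 and whose 5-CH2 is C1. Only C2 and C3 are missing, and diprenylketene supplies both. In one operation the lithiated C1 adds to the ketene carbonyl (C1–C2) and the resulting C3 enolate acylates the ester (C3–C4), closing the carbocycle and setting the quaternary carbon without deprotonating a hindered C–H. The precursor is methyl 5-(4-methylpent-3-enyl)-3-phenylisoxazole-4-carboxylate; reductive N–O cleavage and hydrolysis then reveal the acyl-triketone.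

Key step: step 7

Remarks on the chemistry:
- The target is one enol tautomer of 2-benzoyl-4,4,6-triprenylcyclohexane-1,3,5-trione. The tautomers interconvert freely, the compound has no stereocentre, and all prenyl alkenes carry a gem-dimethyl end, so no alkene geometry has to be set.
- The key step does create one stereocentre (C7 of 14). It is uncontrolled, so 14 is racemic, and the centre is erased by enolisation at the end.
- Dimethyl malonate is used because methyl esters undergo the Krapcho reaction more readily than ethyl esters.
- Ketene 11 must be free of acyl chloride 10, which would acylate 12 directly and then enolise toward C1. It is used in slight excess because diisopropylamine also adds to ketenes.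

Step 1
Reactants: 1 5-methyl-3-phenylisoxazole-4-carboxylic acid; 2 prenyl bromide (1-bromo-3-methylbut-2-ene)
Product: 4 5-(4-methylpent-3-en-1-yl)-3-phenylisoxazole-4-carboxylic acid, via dilithio dianion 3 (not isolated)
Conditions: LiN(iPr)2 (2.1 equiv), THF, –78 °C; then 2 (1.05 equiv), –78 → –20 °C; cold 1 M HCl
Reagents that add atoms: none
Why: Lateral lithiation of the 5-methyl group of the lithium carboxylate (the carboxylate shields the carbonyl from attack and from self-condensation) gives dianion 3, whose carbanion is alkylated by the primary allylic bromide in an SN2 reaction.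

Step 2
Reactants: 4 5-(4-methylpent-3-en-1-yl)-3-phenylisoxazole-4-carboxylic acid
Product: 5 methyl 5-(4-methylpent-3-en-1-yl)-3-phenylisoxazole-4-carboxylate
Conditions: MeI, K2CO3, DMF, rt
Reagents that add atoms: iodomethane, CI
Why: SN2 O-methylation of the potassium carboxylate (esterification by carboxylate alkylation) is mild enough to leave the isoxazole nitrogen and the trisubstituted alkene untouched.

Step 3
Reactants: 6 dimethyl malonate; 2 prenyl bromide (2.2 equiv)
Product: 7 dimethyl 2,2-bis(3-methylbut-2-en-1-yl)propanedioate
Conditions: NaH (2.2 equiv), THF/DMF, 0 → 50 °C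
Reagents that add atoms: none
Why: Malonic ester synthesis, in which the sodium enolate is C-alkylated twice by the reactive primary allylic bromide, the second alkylation being driven by the excess of base and bromide at 50 °C.

Step 4
Reactants: 7 dimethyl 2,2-bis(3-methylbut-2-en-1-yl)propanedioate
Product: 8 methyl 5-methyl-2-(3-methylbut-2-en-1-yl)hex-4-enoate
Conditions: LiCl, H2O, DMSO, 150–160 °C
Reagents that add atoms: none
Why: Krapcho demethoxycarbonylation, in which chloride demethylates one ester by SN2 attack, the carboxylate loses CO2 and the enolate is protonated by water, all under neutral conditions that cannot hydrate or cyclise the prenyl alkenes.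

Step 5
Reactants: 8 methyl 5-methyl-2-(3-methylbut-2-en-1-yl)hex-4-enoate
Product: 9 5-methyl-2-(3-methylbut-2-en-1-yl)hex-4-enoic acid
Conditions: LiOH, THF/MeOH/H2O, 50 °C; then cold 1 M HCl to pH 3
Reagents that add atoms: lithium hydroxide, [Li+].[OH-]
Why: Saponification (acyl substitution by hydroxide) of the α-branched methyl ester, with a cold and brief acidification so that the γ,δ-unsaturated acid should not lactonise.

Step 6
Reactants: 9 5-methyl-2-(3-methylbut-2-en-1-yl)hex-4-enoic acid
Product: 11 diprenylketene [5-methyl-2-(3-methylbut-2-en-1-yl)hexa-1,4-dien-1-one], via diprenylacetyl chloride 10 (not isolated)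
Conditions: (COCl)2, cat. DMF, CH2Cl2, 0 °C → rt, evaporate; Et3N (1.5 equiv), THF, 60 °C; filter under Ar, bulb-to-bulb distil, keep cold in THF
Reagents that add atoms: none
Why: Vilsmeier-type activation converts the acid into acyl chloride 10, and triethylamine then removes the α-proton with loss of chloride (dehydrochlorination of an acyl chloride, the standard ketene preparation) to give a dialkylketene hindered enough to be distilled and stored cold.

Step 7
Reactants: 5 methyl 5-(4-methylpent-3-en-1-yl)-3-phenylisoxazole-4-carboxylate; 11 diprenylketene
Product: 14 5,5,7-tris(3-methylbut-2-en-1-yl)-3-phenyl-1,2-benzoxazole-4,6(5H,7H)-dione (racemic at C7), via lateral lithio ester 12 (not isolated), via ring-open lithium enolate 13 (not isolated)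
Conditions: LiN(iPr)2 (1.1 equiv), THF, –78 °C; 11 (1.3 equiv) added slowly, –78 → 0 °C; AcOH quench at –78 °C
Reagents that add atoms: none
Why: Proposed new method: LiN(iPr)2 removes a proton from the side-chain CH2 next to isoxazole C5 (ring carbon C1, acidified by the heterocycle and vinylogously by the 4-ester), carbanion 12 adds to the carbonyl carbon of ketene 11 (bond C1–C2) to give enolate 13 with the nucleophilic carbon fixed at the diprenyl-bearing C3, and 13 acylates the neighbouring methyl ester (bond C3–C4) with loss of methoxide, which then deprotonates 14 at C7. The closest known reaction type is the Staunton–Weinreb annulation of laterally lithiated ortho-toluates, joined here to two other known events, the addition of organolithiums to ketenes to give regiodefined enolates and the lateral lithiation of 5-alkylisoxazole-4-carboxylates. The single new ring, the six-membered carbocycle fused to the isoxazole, closes in a 6-exo-trig mode (enolate carbon onto the ester carbonyl). The one new stereocentre, C7 of 14, forms without control, so 14 is racemic, and the centre is erased by enolisation in the final product. The selectivity needed is C- over O-acylation of a tetrasubstituted enolate and no proton shift from C1 to C3 before closure; the lithium counter-ion in THF without polar additives favours carbon attack, the enol lactone from O-attack can be reopened by lithium methoxide, and only the carbocycle is drained irreversibly as its stabilised C7 enolate.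

Step 8
Reactants: 14 5,5,7-tris(3-methylbut-2-en-1-yl)-3-phenyl-1,2-benzoxazole-4,6(5H,7H)-dione
Product: 15 2-[amino(phenyl)methylidene]-4,4,6-tris(3-methylbut-2-en-1-yl)cyclohexane-1,3,5-trione (tautomeric mixture, racemic and enolisable at C6)
Conditions: Mo(CO)6 (0.6 equiv), MeCN/H2O, 80 °C
Reagents that add atoms: none
Why: Reductive cleavage of the weak isoxazole N–O bond by zerovalent molybdenum, with water as the proton source, gives the primary enaminone (vinylogous amide) and should leave trisubstituted alkenes and ketones untouched.

Step 9
Reactants: 15 2-[amino(phenyl)methylidene]-4,4,6-tris(3-methylbut-2-en-1-yl)cyclohexane-1,3,5-trione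
Product: 16 2-benzoyl-3,5-dihydroxy-4,4,6-tris(3-methylbut-2-en-1-yl)cyclohexa-2,5-dien-1-one (target)
Conditions: 2 M NaOH, EtOH/H2O, 70 °C, Ar (degassed); then cold 1 M HCl to pH 3
Reagents that add atoms: sodium hydroxide, [Na+].[OH-]
Why: Hydroxide adds to the enamine carbon of the vinylogous amide and ammonia is expelled (addition–elimination hydrolysis of an enaminone), base being chosen over acid because acid would cyclise the prenyl groups onto the enol oxygens; the product enolises to the target tautomer and the C6 stereocentre vanishes.

Compound list
1 | 5-methyl-3-phenylisoxazole-4-carboxylic acid | Cc1onc(-c2ccccc2)c1C(=O)O | starting material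
2 | prenyl bromide (1-bromo-3-methylbut-2-ene) | CC(C)=CCBr | starting material
3 | lithium 5-(lithiomethyl)-3-phenylisoxazole-4-carboxylate (dilithio dianion) | [Li+].[Li+].[CH2-]c1onc(-c2ccccc2)c1C([O-])=O | intermediate
4 | 5-(4-methylpent-3-en-1-yl)-3-phenylisoxazole-4-carboxylic acid | CC(C)=CCCc1onc(-c2ccccc2)c1C(=O)O | intermediate
5 | methyl 5-(4-methylpent-3-en-1-yl)-3-phenylisoxazole-4-carboxylate | COC(=O)c1c(CCC=C(C)C)onc1-c1ccccc1 | intermediate
6 | dimethyl malonate | COC(=O)CC(=O)OC | starting material
7 | dimethyl 2,2-bis(3-methylbut-2-en-1-yl)propanedioate | COC(=O)C(CC=C(C)C)(CC=C(C)C)C(=O)OC | intermediate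
8 | methyl 5-methyl-2-(3-methylbut-2-en-1-yl)hex-4-enoate | COC(=O)C(CC=C(C)C)CC=C(C)C | intermediate
9 | 5-methyl-2-(3-methylbut-2-en-1-yl)hex-4-enoic acid | OC(=O)C(CC=C(C)C)CC=C(C)C | intermediate
10 | 5-methyl-2-(3-methylbut-2-en-1-yl)hex-4-enoyl chloride (diprenylacetyl chloride) | ClC(=O)C(CC=C(C)C)CC=C(C)C | intermediate
11 | diprenylketene, 5-methyl-2-(3-methylbut-2-en-1-yl)hexa-1,4-dien-1-one | CC(C)=CCC(=C=O)CC=C(C)C | intermediate
12 | lithium salt of 5 deprotonated at the CH2 next to the isoxazole (lateral lithio ester) | [Li+].COC(=O)c1c([CH-]CC=C(C)C)onc1-c1ccccc1 | intermediate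
13 | lithium enolate of methyl 5-[7-methyl-3-(3-methylbut-2-en-1-yl)-2-oxo-1-(3-methylbut-2-en-1-yl)oct-6-en-1-yl]-3-phenylisoxazole-4-carboxylate, enolised toward the diprenyl carbon (ring-open enolate) | [Li+].COC(=O)c1c(C(CC=C(C)C)C([O-])=C(CC=C(C)C)CC=C(C)C)onc1-c1ccccc1 | intermediate
14 | 5,5,7-tris(3-methylbut-2-en-1-yl)-3-phenyl-1,2-benzoxazole-4,6(5H,7H)-dione, racemic at C7 | O=C1C(CC=C(C)C)c2onc(-c3ccccc3)c2C(=O)C1(CC=C(C)C)CC=C(C)C | intermediate
15 | 2-[amino(phenyl)methylidene]-4,4,6-tris(3-methylbut-2-en-1-yl)cyclohexane-1,3,5-trione, racemic at C6, mobile exocyclic alkene geometry | NC(c1ccccc1)=C1C(=O)C(CC=C(C)C)C(=O)C(CC=C(C)C)(CC=C(C)C)C1=O | intermediate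
16 | 2-benzoyl-3,5-dihydroxy-4,4,6-tris(3-methylbut-2-en-1-yl)cyclohexa-2,5-dien-1-one, no stereocentre | CC(C)=CCC1=C(O)C(CC=C(C)C)(CC=C(C)C)C(O)=C(C(=O)c2ccccc2)C1=O | target

Total step count: 9. Longest linear sequence: 7 steps (steps 3 to 9, from dimethyl malonate).

Steps most likely to fail

Step 7 (proposed new method). After the ketene addition the hindered enolate may acylate through oxygen, or a proton may shift from the acidic C1–H to C3 and leave the conjugated enolate, which cannot close the ring. Ketene may also be consumed by diisopropylamine. The fallback uses known chemistry, makes the same two bonds in the reverse order and needs no ketene. It sets out from acid 4 and ester 8. Acid 4 is converted with (COCl)2 and cat. DMF in CH2Cl2 into 5-(4-methylpent-3-en-1-yl)-3-phenylisoxazole-4-carbonyl chloride F1. The lithium enolate of 8 (LiN(iPr)2, THF, –78 °C) is C-acylated by F1 (crossed Claisen acylation of an ester enolate, bond C3–C4) to give the quaternary β-keto ester methyl 2,2-bis(3-methylbut-2-en-1-yl)-3-[5-(4-methylpent-3-en-1-yl)-3-phenylisoxazol-4-yl]-3-oxopropanoate F2. LiN(SiMe3)2 (2.2 equiv, THF, –78 → 0 °C) then removes a proton from the side-chain CH2, now vinylogously activated by the 4-acyl group, and the lateral anion closes on the methyl ester (Dieckmann-type intramolecular Claisen condensation, bond C1–C2). The fallback comes back to the route at 14.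

Step 6. Dehydrochlorination of the α,α-dialkyl acyl chloride may be sluggish, HCl may add to the prenyl alkenes while the chloride is formed, and the ketene may dimerise or hydrolyse during isolation. The fallback makes the ketene by thermal fragmentation instead of elimination and sets out from prenyl bromide 2. Commercial 2,2-dimethyl-1,3-dioxane-4,6-dione is dialkylated with 2 (K2CO3, DMF, rt) to give 2,2-dimethyl-5,5-bis(3-methylbut-2-en-1-yl)-1,3-dioxane-4,6-dione F3. Flash vacuum pyrolysis of F3 (about 450–500 °C, below 0.1 mbar) expels acetone and CO2. The ketene is collected cold, freed from acetone under vacuum and taken up in THF. The fallback comes back to the route at 11.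

Step 9. The doubly stabilised vinylogous amide may resist hydroxide, and forcing may bring retro-Claisen loss of the benzoyl group or air oxidation of the electron-rich triketone anion. The fallback leaves the isoxazole route and reaches the target by dearomatising C-prenylation of an acylphloroglucinol. It sets out from prenyl bromide 2. Benzene-1,3,5-triol is benzoylated (PhCOCl, AlCl3, PhNO2, Friedel–Crafts acylation) to (2,4,6-trihydroxyphenyl)(phenyl)methanone F4. With 2 (3 equiv) and NaOMe in MeOH at 0 °C the ring carbons are prenylated in turn, through the 3,5-diprenyl stage [2,4,6-trihydroxy-3,5-bis(3-methylbut-2-en-1-yl)phenyl](phenyl)methanone F5. The third prenyl group enters at a carbon that already carries one, which breaks the aromaticity. The fallback comes back to the route at 16.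

Further compounds
F1 | step 7 | 5-(4-methylpent-3-en-1-yl)-3-phenylisoxazole-4-carbonyl chloride | CC(C)=CCCc1onc(-c2ccccc2)c1C(Cl)=O
F2 | step 7 | methyl 2,2-bis(3-methylbut-2-en-1-yl)-3-[5-(4-methylpent-3-en-1-yl)-3-phenylisoxazol-4-yl]-3-oxopropanoate | COC(=O)C(CC=C(C)C)(CC=C(C)C)C(=O)c1c(CCC=C(C)C)onc1-c1ccccc1
F3 | step 6 | 2,2-dimethyl-5,5-bis(3-methylbut-2-en-1-yl)-1,3-dioxane-4,6-dione | CC(C)=CCC1(CC=C(C)C)C(=O)OC(C)(C)OC1=O
F4 | step 9 | (2,4,6-trihydroxyphenyl)(phenyl)methanone | O=C(c1ccccc1)c1c(O)cc(O)cc1O
F5 | step 9 | [2,4,6-trihydroxy-3,5-bis(3-methylbut-2-en-1-yl)phenyl](phenyl)methanone | O=C(c1ccccc1)c1c(O)c(CC=C(C)C)c(O)c(CC=C(C)C)c1O
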